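The tetrahydrofuran ring (O1, C2–C5) is closed at its C3–C4 bond, the lignan C8–C8' bond. The feature exploited is that C3 bears a CH2OH, i.e. an oxygen on the carbon next to the bond-forming atom, and C4 a benzyl group: C3 is therefore generated as the carbon radical of a titanocene-opened terminal epoxide, and C4 is the inner alkene carbon of a cinnamyl ether. One 5-exo-trig radical cyclisation of an acyclic (R)-benzylic epoxy cinnamyl ether forms the ring, unveils both side chains and sets C3 and C4 from C2 alone. The threo-(S,S) guaiacylglycerol arm is then built on the ring-A phenol by an Evans syn-glycolate aldol.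

Key step: step 6

Remarks on the chemistry. Ring A is the aryl group on C2 of the tetrahydrofuran (it carries the ether arm), ring B the aryl of the C4 benzyl group, ring C the aryl of the glycerol arm. Lignan numbering: C7 = ring C2, C8 = ring C3, C8' = ring C4, C9' = ring C5, C9 = the CH2OH carbon on C3. Assumption: compounds 1, 4 and 10 are catalogue chemicals (1 would otherwise come in one step from vanillin, allyl bromide and K2CO3).

Step 1
Reactants: 1 4-(allyloxy)-3-methoxybenzaldehyde
Product: 2 rac-1-[4-(allyloxy)-3-methoxyphenyl]prop-2-en-1-ol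
Conditions: CH2=CHMgBr (1.2 equiv), THF, −78 to 0 °C; aq. NH4Cl (neutral work-up)
Reagents that add atoms: vinylmagnesium bromide, C=C[Mg]Br
Why: Grignard 1,2-addition to the aryl aldehyde gives the allylic carbinol as a racemate whose stereocentre (the later ring C2) is resolved in step 2.

Step 2
Reactants: 2 rac-1-[4-(allyloxy)-3-methoxyphenyl]prop-2-en-1-ol
Product: 3 (R)-[4-(allyloxy)-3-methoxyphenyl][(S)-oxiran-2-yl]methanol
Conditions: Ti(OiPr)4 (0.15 equiv), D-(−)-diisopropyl tartrate (0.2 equiv), t-BuOOH (0.5 equiv), 4 Å molecular sieves, CH2Cl2, −20 °C, stopped near 45% conversion; aq. Na2SO4 work-up without acid; chromatography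
Reagents that add atoms: tert-butyl hydroperoxide, CC(C)(C)OO
Why: Sharpless kinetic resolution: with D-(−)-tartrate the (S)-carbinol is the fast-reacting enantiomer and is epoxidised on the reagent-controlled face to the erythro epoxy alcohol, so the carbinol centre of 3 is fixed as R (the descriptor changes only because oxiranyl outranks aryl), slow-reacting (R)-2 stays behind and is removed, and the isolated allyl ether is untouched because only the allylic alcohol binds titanium.

Step 3
Reactants: 4 4-(benzyloxy)-3-methoxybenzaldehyde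
Product: 5 rac-1-[4-(benzyloxy)-3-methoxyphenyl]prop-2-en-1-ol
Conditions: CH2=CHMgBr (1.2 equiv), THF, −78 to 0 °C; aq. NH4Cl
Reagents that add atoms: vinylmagnesium bromide, C=C[Mg]Br
Why: Grignard 1,2-addition as in step 1; the racemic centre is destroyed in step 4.

Step 4
Reactants: 5 rac-1-[4-(benzyloxy)-3-methoxyphenyl]prop-2-en-1-ol
Product: 6 (E)-1-(benzyloxy)-4-(3-bromoprop-1-en-1-yl)-2-methoxybenzene
Conditions: PBr3 (0.4 equiv), Et2O, −10 to 0 °C; used crude at once
Reagents that add atoms: phosphorus tribromide, BrP(Br)Br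
Why: Bromination of an aryl vinyl carbinol with allylic transposition (SN2' or ion-pair return at the terminus) should give the conjugated, thermodynamically preferred (E)-cinnamyl bromide, which is used directly because the electron-rich bromide is labile.

Step 5
Reactants: 3 (R)-[4-(allyloxy)-3-methoxyphenyl][(S)-oxiran-2-yl]methanol; 6 (E)-1-(benzyloxy)-4-(3-bromoprop-1-en-1-yl)-2-methoxybenzene
Product: 7 (S)-2-[(R)-[4-(allyloxy)-3-methoxyphenyl]{[(E)-3-[4-(benzyloxy)-3-methoxyphenyl]prop-2-en-1-yl]oxy}methyl]oxirane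
Conditions: NaH (1.1 equiv), n-Bu4NI (cat.), THF–DMF, −20 to 0 °C
Reagents that add atoms: none
Why: Williamson etherification: the sodium alkoxide of 3 is alkylated by the highly reactive allylic bromide at low temperature, faster than epoxide migration (Payne rearrangement), and the C–O bond at the stereocentre is not broken, so its configuration is kept.

Step 6
Reactants: 7 (S)-2-[(R)-[4-(allyloxy)-3-methoxyphenyl]{[(E)-3-[4-(benzyloxy)-3-methoxyphenyl]prop-2-en-1-yl]oxy}methyl]oxirane
Product: 8 [(2S,3R,4R)-2-[4-(allyloxy)-3-methoxyphenyl]-4-[4-(benzyloxy)-3-methoxybenzyl]tetrahydrofuran-3-yl]methanol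
Conditions: Cp2TiCl2 (2.5 equiv), Zn, THF, rt, the green Cp2TiCl solution added slowly to 7 (0.02 M); aq. NaH2PO4; chromatography
Reagents that add atoms: none
Why: Cp2TiCl (trivalent titanium, made from Cp2TiCl2 and Zn) transfers one electron to the oxirane, which opens at its substituted C–O bond to the secondary β-titanoxy radical at C3; this radical adds to the inner carbon of the cinnamyl double bond to form C3–C4, and the benzylic radical so formed is reduced by a second Cp2TiCl and protonated on work-up (or takes hydrogen from THF). The closest known reaction type is the Nugent–RajanBabu reductive epoxide opening with radical cyclisation, which has been used on aryl epoxy cinnamyl ethers of this kind to make furanoid lignans. The tetrahydrofuran closes in the 5-exo-trig mode. Both new stereocentres are controlled by the existing C2 centre through a chair-like Beckwith–Houk transition state with the C2 aryl pseudo-equatorial: the CH2O[Ti] group on C3 comes out trans to the aryl (2,3-trans) and cis to the forming benzylic branch on C4 (3,4-cis, the 1,5-cis rule for 1-substituted hexenyl radicals), and the oxirane configuration is irrelevant because C3 becomes planar. The step needs regioselective opening to the secondary radical, secured by radical stability, and ring closure faster than capture of the radical by a second Cp2TiCl followed by β-elimination to the alkene, secured by the styrene-type acceptor and slow addition at high dilution. The allyl aryl ether and the benzyl ether should be inert because no favourable ring size is open to them and Cp2TiCl does not reduce them.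

Step 7
Reactants: 8 [(2S,3R,4R)-2-[4-(allyloxy)-3-methoxyphenyl]-4-[4-(benzyloxy)-3-methoxybenzyl]tetrahydrofuran-3-yl]methanol
Product: 9 4-[(2S,3R,4R)-4-[4-(benzyloxy)-3-methoxybenzyl]-3-(hydroxymethyl)tetrahydrofuran-2-yl]-2-methoxyphenol
Conditions: Pd(PPh3)4 (5 mol%), morpholine (5 equiv), THF, rt
Reagents that add atoms: none
Why: Tsuji–Trost deallylation: zerovalent palladium ionises only the aryl allyl ether (phenoxide leaving group) and morpholine traps the π-allyl, leaving the benzyl ether, the cyclic benzylic ether and the three stereocentres untouched.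

Step 8
Reactants: 10 (R)-4-benzyloxazolidin-2-one
Product: 11 (R)-4-benzyl-3-(2-bromoacetyl)oxazolidin-2-one
Conditions: n-BuLi (1.0 equiv), THF, −78 °C; BrCH2COBr (1.1 equiv), −78 °C
Reagents that add atoms: bromoacetyl bromide, BrCC(Br)=O
Why: N-Acylation of the lithiated oxazolidinone at the acyl bromide, which is far more electrophilic than the alkyl bromide; the auxiliary stereocentre is not involved.

Step 9
Reactants: 9 4-[(2S,3R,4R)-4-[4-(benzyloxy)-3-methoxybenzyl]-3-(hydroxymethyl)tetrahydrofuran-2-yl]-2-methoxyphenol; 11 (R)-4-benzyl-3-(2-bromoacetyl)oxazolidin-2-one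
Product: 12 (R)-4-benzyl-3-[2-[4-[(2S,3R,4R)-4-[4-(benzyloxy)-3-methoxybenzyl]-3-(hydroxymethyl)tetrahydrofuran-2-yl]-2-methoxyphenoxy]acetyl]oxazolidin-2-one
Conditions: K2CO3 (1.5 equiv), MeCN, rt
Reagents that add atoms: none
Why: Williamson-type SN2 displacement of the activated α-bromo imide by the potassium phenoxide; carbonate does not deprotonate the primary alcohol, so only the ring-A phenol is alkylated.

Step 10
Reactants: 12 (R)-4-benzyl-3-[2-[4-[(2S,3R,4R)-4-[4-(benzyloxy)-3-methoxybenzyl]-3-(hydroxymethyl)tetrahydrofuran-2-yl]-2-methoxyphenoxy]acetyl]oxazolidin-2-one; 4 4-(benzyloxy)-3-methoxybenzaldehyde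
Product: 14 (R)-4-benzyl-3-[(2R,3S)-3-[4-(benzyloxy)-3-methoxyphenyl]-2-[4-[(2S,3R,4R)-4-[4-(benzyloxy)-3-methoxybenzyl]-3-(hydroxymethyl)tetrahydrofuran-2-yl]-2-methoxyphenoxy]-3-hydroxypropanoyl]oxazolidin-2-one, via bis-borylated Z-enolate 13 (not isolated)
Conditions: Bu2BOTf (2.3 equiv), iPr2NEt (2.6 equiv), CH2Cl2, −78 to 0 °C; 4 (1.3 equiv), −78 to 0 °C; pH 7 buffer, MeOH, H2O2, 0 °C
Reagents that add atoms: dibutylboron trifluoromethanesulfonate, CCCCB(CCCC)OS(=O)(=O)C(F)(F)F (its boron groups are carried only in 13 and leave on work-up)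
Why: Evans syn-glycolate aldol: one equivalent of Bu2BOTf masks the primary hydroxyl as its borinate and a second forms the Z boron enolate 13, which adds to the aldehyde through a Zimmerman–Traxler chair on the enolate face away from the benzyl group of the (R)-auxiliary to set both new centres as (2R,3S), the syn (threo) arrangement, before oxidative work-up frees the alcohol.

Step 11
Reactants: 14 (R)-4-benzyl-3-[(2R,3S)-3-[4-(benzyloxy)-3-methoxyphenyl]-2-[4-[(2S,3R,4R)-4-[4-(benzyloxy)-3-methoxybenzyl]-3-(hydroxymethyl)tetrahydrofuran-2-yl]-2-methoxyphenoxy]-3-hydroxypropanoyl]oxazolidin-2-one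
Product: 15 (1S,2S)-1-[4-(benzyloxy)-3-methoxyphenyl]-2-[4-[(2S,3R,4R)-4-[4-(benzyloxy)-3-methoxybenzyl]-3-(hydroxymethyl)tetrahydrofuran-2-yl]-2-methoxyphenoxy]propane-1,3-diol
Conditions: NaBH4 (4 equiv), THF–H2O (4:1), 0 °C to rt
Reagents that add atoms: none
Why: Reductive cleavage of the N-acyloxazolidinone by borohydride at the exocyclic carbonyl gives the primary alcohol without touching the two new stereocentres (the C2 descriptor becomes S only through the change in substituent ranking) and returns the auxiliary 10.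

Step 12
Reactants: 15 (1S,2S)-1-[4-(benzyloxy)-3-methoxyphenyl]-2-[4-[(2S,3R,4R)-4-[4-(benzyloxy)-3-methoxybenzyl]-3-(hydroxymethyl)tetrahydrofuran-2-yl]-2-methoxyphenoxy]propane-1,3-diol
Product: 16 (1S,2S)-1-(4-hydroxy-3-methoxyphenyl)-2-[4-[(2S,3R,4R)-4-(4-hydroxy-3-methoxybenzyl)-3-(hydroxymethyl)tetrahydrofuran-2-yl]-2-methoxyphenoxy]propane-1,3-diol
Conditions: H2 (1 atm), Pd/C (10 wt%), EtOAc–MeOH, rt, stopped at full O-debenzylation
Reagents that add atoms: none
Why: Hydrogenolysis of the two aryl benzyl ethers over palladium is much faster under neutral conditions than cleavage of the benzylic C–O bonds of the tetrahydrofuran and of the carbinol, so stopping at full O-debenzylation should give the target with all five stereocentres intact.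

Compound list
1 | 4-(allyloxy)-3-methoxybenzaldehyde | C=CCOc1ccc(C=O)cc1OC | starting material
2 | rac-1-[4-(allyloxy)-3-methoxyphenyl]prop-2-en-1-ol | C=CCOc1ccc(C(O)C=C)cc1OC | intermediate
3 | (R)-[4-(allyloxy)-3-methoxyphenyl][(S)-oxiran-2-yl]methanol | O[C@H](c1ccc(OCC=C)c(OC)c1)[C@@H]1CO1 | intermediate
4 | 4-(benzyloxy)-3-methoxybenzaldehyde | O=Cc1ccc(OCc2ccccc2)c(OC)c1 | starting material
5 | rac-1-[4-(benzyloxy)-3-methoxyphenyl]prop-2-en-1-ol | C=CC(O)c1ccc(OCc2ccccc2)c(OC)c1 | intermediate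
6 | (E)-1-(benzyloxy)-4-(3-bromoprop-1-en-1-yl)-2-methoxybenzene | BrC/C=C/c1ccc(OCc2ccccc2)c(OC)c1 | intermediate
7 | (S)-2-[(R)-[4-(allyloxy)-3-methoxyphenyl]{[(E)-3-[4-(benzyloxy)-3-methoxyphenyl]prop-2-en-1-yl]oxy}methyl]oxirane | COc1cc(/C=C/CO[C@H](c2ccc(OCC=C)c(OC)c2)[C@@H]2CO2)ccc1OCc1ccccc1 | intermediate
8 | [(2S,3R,4R)-2-[4-(allyloxy)-3-methoxyphenyl]-4-[4-(benzyloxy)-3-methoxybenzyl]tetrahydrofuran-3-yl]methanol | COc1cc(C[C@H]2CO[C@H](c3ccc(OCC=C)c(OC)c3)[C@H]2CO)ccc1OCc1ccccc1 | intermediate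
9 | 4-[(2S,3R,4R)-4-[4-(benzyloxy)-3-methoxybenzyl]-3-(hydroxymethyl)tetrahydrofuran-2-yl]-2-methoxyphenol | COc1cc(C[C@H]2CO[C@H](c3ccc(O)c(OC)c3)[C@H]2CO)ccc1OCc1ccccc1 | intermediate
10 | (R)-4-benzyloxazolidin-2-one | O=C1N[C@H](Cc2ccccc2)CO1 | starting material
11 | (R)-4-benzyl-3-(2-bromoacetyl)oxazolidin-2-one | O=C1OC[C@@H](Cc2ccccc2)N1C(=O)CBr | intermediate
12 | (R)-4-benzyl-3-[2-[4-[(2S,3R,4R)-4-[4-(benzyloxy)-3-methoxybenzyl]-3-(hydroxymethyl)tetrahydrofuran-2-yl]-2-methoxyphenoxy]acetyl]oxazolidin-2-one | COc1cc(C[C@H]2CO[C@H](c3ccc(OCC(=O)N4C(=O)OC[C@H]4Cc4ccccc4)c(OC)c3)[C@H]2CO)ccc1OCc1ccccc1 | intermediate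
13 | Z dibutylboron enolate of 12 carrying the primary hydroxyl as its dibutylborinate | COc1cc(C[C@H]2CO[C@H](c3ccc(O/C=C(\OB(CCCC)CCCC)N4C(=O)OC[C@H]4Cc4ccccc4)c(OC)c3)[C@H]2COB(CCCC)CCCC)ccc1OCc1ccccc1 | intermediate (not isolated)
14 | (R)-4-benzyl-3-[(2R,3S)-3-[4-(benzyloxy)-3-methoxyphenyl]-2-[4-[(2S,3R,4R)-4-[4-(benzyloxy)-3-methoxybenzyl]-3-(hydroxymethyl)tetrahydrofuran-2-yl]-2-methoxyphenoxy]-3-hydroxypropanoyl]oxazolidin-2-one | COc1cc(C[C@H]2CO[C@H](c3ccc(O[C@@H](C(=O)N4C(=O)OC[C@H]4Cc4ccccc4)[C@@H](O)c4ccc(OCc5ccccc5)c(OC)c4)c(OC)c3)[C@H]2CO)ccc1OCc1ccccc1 | intermediate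
15 | (1S,2S)-1-[4-(benzyloxy)-3-methoxyphenyl]-2-[4-[(2S,3R,4R)-4-[4-(benzyloxy)-3-methoxybenzyl]-3-(hydroxymethyl)tetrahydrofuran-2-yl]-2-methoxyphenoxy]propane-1,3-diol | COc1cc(C[C@H]2CO[C@H](c3ccc(O[C@@H](CO)[C@@H](O)c4ccc(OCc5ccccc5)c(OC)c4)c(OC)c3)[C@H]2CO)ccc1OCc1ccccc1 | intermediate
16 | (1S,2S)-1-(4-hydroxy-3-methoxyphenyl)-2-[4-[(2S,3R,4R)-4-(4-hydroxy-3-methoxybenzyl)-3-(hydroxymethyl)tetrahydrofuran-2-yl]-2-methoxyphenoxy]propane-1,3-diol (CNP0226724.1) | COc1cc(C[C@H]2CO[C@H](c3ccc(O[C@@H](CO)[C@@H](O)c4ccc(O)c(OC)c4)c(OC)c3)[C@H]2CO)ccc1O | target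

Total step count: 12. Longest linear sequence: 9 steps (steps 1, 2, 5, 6, 7, 9, 10, 11, 12, from 1 to 16); steps 3–4 and step 8 are side branches.

Steps most likely to fail

Step 6. The C3 radical may be captured by a second Cp2TiCl and lose the titanoxy group by β-elimination (deoxygenation back to the alkene) before it closes the ring. Fallback from 7 to 8, generating the same radical without titanium: aqueous NaOH in dioxane at 90 °C opens the oxirane at its CH2 group to (2S,3R)-3-[4-(allyloxy)-3-methoxyphenyl]-3-{[(E)-3-[4-(benzyloxy)-3-methoxyphenyl]prop-2-en-1-yl]oxy}propane-1,2-diol F1. 1,1'-Thiocarbonyldiimidazole in THF at 60 °C then closes (S)-4-[(R)-[4-(allyloxy)-3-methoxyphenyl]{[(E)-3-[4-(benzyloxy)-3-methoxyphenyl]prop-2-en-1-yl]oxy}methyl]-1,3-dioxolane-2-thione F2. Slow addition of Bu3SnH with AIBN in toluene at 80 °C should fragment F2 (Barton-type) to the secondary C3 radical, which closes 5-exo-trig under the same transition-state control to the S-tributylstannyl thiocarbonate of 8 F3. K2CO3 in MeOH cleaves F3 to 8, where the route is rejoined.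

Step 2. The two enantiomers of this aryl vinyl carbinol may be discriminated too weakly, so that the epoxy alcohol taken as product carries too much of its enantiomer. Fallback from 2 to 3 by an acylative resolution followed by epoxidation of a single enantiomer: immobilised Candida antarctica lipase B (Novozym 435) with vinyl acetate in MTBE at rt acylates the (R)-carbinol to (R)-1-[4-(allyloxy)-3-methoxyphenyl]prop-2-en-1-yl acetate F5 and leaves (S)-1-[4-(allyloxy)-3-methoxyphenyl]prop-2-en-1-ol F4. After separation, F4 is epoxidised in the matched sense with Ti(OiPr)4, D-(−)-diisopropyl tartrate and t-BuOOH in CH2Cl2 at −20 °C to 3.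

Step 10. The free primary hydroxyl may sequester the boron triflate so that enolisation stalls, and the excess Lewis acid may ionise the benzylic ether bond at C2 of the tetrahydrofuran. Fallback from 12 to 15 with covalent masking and normal stoichiometry: Ac2O, pyridine and DMAP give [(2S,3R,4R)-2-[4-[2-[(R)-4-benzyl-2-oxooxazolidin-3-yl]-2-oxoethoxy]-3-methoxyphenyl]-4-[4-(benzyloxy)-3-methoxybenzyl]tetrahydrofuran-3-yl]methyl acetate F6. The Evans aldol with Bu2BOTf (1.1 equiv), iPr2NEt and 4 then gives the (2R,3S) syn adduct as its acetate, [(2S,3R,4R)-2-[4-[(1R,2S)-1-[(R)-4-benzyl-2-oxooxazolidine-3-carbonyl]-2-[4-(benzyloxy)-3-methoxyphenyl]-2-hydroxyethoxy]-3-methoxyphenyl]-4-[4-(benzyloxy)-3-methoxybenzyl]tetrahydrofuran-3-yl]methyl acetate F7. LiBH4 in THF–MeOH at 0 °C removes the auxiliary and the acetate in one operation to give 15.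

Further compounds
F1 | step 6 | (2S,3R)-3-[4-(allyloxy)-3-methoxyphenyl]-3-{[(E)-3-[4-(benzyloxy)-3-methoxyphenyl]prop-2-en-1-yl]oxy}propane-1,2-diol | COc1cc(/C=C/CO[C@H](c2ccc(OCC=C)c(OC)c2)[C@@H](O)CO)ccc1OCc1ccccc1
F2 | step 6 | (S)-4-[(R)-[4-(allyloxy)-3-methoxyphenyl]{[(E)-3-[4-(benzyloxy)-3-methoxyphenyl]prop-2-en-1-yl]oxy}methyl]-1,3-dioxolane-2-thione | COc1cc(/C=C/CO[C@H](c2ccc(OCC=C)c(OC)c2)[C@@H]2COC(=S)O2)ccc1OCc1ccccc1
F3 | step 6 | O-{[(2S,3R,4R)-2-[4-(allyloxy)-3-methoxyphenyl]-4-[4-(benzyloxy)-3-methoxybenzyl]tetrahydrofuran-3-yl]methyl} S-(tributylstannyl) thiocarbonate | COc1cc(C[C@H]2CO[C@H](c3ccc(OCC=C)c(OC)c3)[C@H]2COC(=O)S[Sn](CCCC)(CCCC)CCCC)ccc1OCc1ccccc1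
F4 | step 2 | (S)-1-[4-(allyloxy)-3-methoxyphenyl]prop-2-en-1-ol | O[C@H](c1ccc(OCC=C)c(OC)c1)C=C
F5 | step 2 | (R)-1-[4-(allyloxy)-3-methoxyphenyl]prop-2-en-1-yl acetate | CC(=O)O[C@@H](c1ccc(OCC=C)c(OC)c1)C=C
F6 | step 10 | [(2S,3R,4R)-2-[4-[2-[(R)-4-benzyl-2-oxooxazolidin-3-yl]-2-oxoethoxy]-3-methoxyphenyl]-4-[4-(benzyloxy)-3-methoxybenzyl]tetrahydrofuran-3-yl]methyl acetate | COc1cc(C[C@H]2CO[C@H](c3ccc(OCC(=O)N4C(=O)OC[C@H]4Cc4ccccc4)c(OC)c3)[C@H]2COC(C)=O)ccc1OCc1ccccc1
F7 | step 10 | [(2S,3R,4R)-2-[4-[(1R,2S)-1-[(R)-4-benzyl-2-oxooxazolidine-3-carbonyl]-2-[4-(benzyloxy)-3-methoxyphenyl]-2-hydroxyethoxy]-3-methoxyphenyl]-4-[4-(benzyloxy)-3-methoxybenzyl]tetrahydrofuran-3-yl]methyl acetate | COc1cc(C[C@H]2CO[C@H](c3ccc(O[C@@H](C(=O)N4C(=O)OC[C@H]4Cc4ccccc4)[C@@H](O)c4ccc(OCc5ccccc5)c(OC)c4)c(OC)c3)[C@H]2COC(C)=O)ccc1OCc1ccccc1
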